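**Retrosynthetic overview**

1. Target 20 ⇐ diol 19 (acetylation at C15) ⇐ epoxide 18 ⇐ 8(17)-ene 17 ⇐ 8-ketone 16: the 8α-OH/8β-CH3 pair comes from C8=O by methylenation (C17), α-face epoxidation and hydride opening, the same hydride reducing the ester.
2. Side chain: C13=C14 by Horner–Wadsworth–Emmons olefination of a C13 methyl ketone; C9–C11 by Mukaiyama–Michael addition of a C8/C9 silyl enol ether to methyl vinyl ketone.
3. Ring A (C10, C1, C2, C3, C4, C5) is closed last, by the C3–C4 bond: the C4–C7 bond of a cyclobutane next to the C8 ketone is cut, and the tertiary C4 cation so released is captured by a vinylsilane (C1–C3) that sits on C10.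
4. Ring B (C5–C10) is the six-membered ring of (1R,5R)-(+)-verbenone, which also brings C20, C4 with C18 and C19, and the C5 stereocentre; C1–C3 enter by conjugate addition at C10, anti to the CMe2 bridge, which fixes the trans ring fusion in advance. Ring order: B (present in 1), then A (step 4).
5. Enabling feature: the gem-dimethyl carbon C4 of ring A is bonded to C5, and C7 of ring B is 1,3 to C5 and α to the oxygen-bearing C8; a C4–C7 bond therefore maps rings A/B onto the pinane cyclobutane, whose strain next to C8=O delivers C4 as a cation where ring A must close.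

Key step: step 4

Remark: labdane numbering (C1–C20) is used for all intermediates (verbenone C4, C3, C2, C1, C7, C5, C6 become C10, C9, C8, C7, C6, C5, C4); the target is read as the normal-series (5S,8R,9R,10S,13E) labdane, and (1R,5R)-(+)-verbenone is taken as a commercial starting material.

**Step 1**
Reactants: 1 (1R,5R)-(+)-verbenone; 2 allyltrimethylsilane
Product: 5 Me3Si enol ether of the 1,4-adduct (silylallyl chain anti to the CMe2 bridge), via silylallyllithium 3 (not isolated), via silylallylcopper 4 (not isolated)
Conditions: 2, s-BuLi, TMEDA, THF, −78 → −30 °C; CuBr·SMe2, −78 °C; Me3SiCl, then 1, −78 → −40 °C; Et3N, pentane, filtration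
Reagents that add atoms: chlorotrimethylsilane, C[Si](C)(C)Cl
Why: Conjugate (1,4-) addition of an allylic organocopper reagent with Me3SiCl trapping: the silyl-substituted allyl unit should bond through its unsubstituted CH2 terminus (giving the E-vinylsilane) to C10 on the face opposite the CMe2 bridge, which sets the quaternary C10 with C20 syn and C1 anti to C4, and the adduct is held as the C8/C9 silyl enol ether, the only enol ether this ketone can form because C7 is a bridgehead.

**Step 2**
Reactants: 5 Me3Si enol ether of the 1,4-adduct; 6 methyl vinyl ketone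
Product: 8 bicyclic 1,5-diketone (3-oxobutyl group on C9), via silyl enol ether 7 (not isolated)
Conditions: 6 (1.5 equiv), Sc(OTf)3 (5 mol %), CH2Cl2, −78 °C; then 1 M HCl, THF, 0 °C
Reagents that add atoms: none
Why: Mukaiyama–Michael addition under Sc(OTf)3 catalysis: C9 of the silyl enol ether adds to the enone terminus, anti to the CMe2 bridge (this C9 configuration is provisional and is reset in step 4), the silyl group moves to the new enolate oxygen (7) and is removed on work-up, and the low temperature keeps the Lewis acid from opening the cyclobutane.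

**Step 3**
Reactants: 8 bicyclic 1,5-diketone; 9 triethyl phosphonoacetate
Product: 11 bicyclic keto enoate (13E), via sodium phosphonate 10 (not isolated)
Conditions: 9, NaH, THF, 0 °C; then 8, 0 °C → rt
Reagents that add atoms: none
Why: Horner–Wadsworth–Emmons olefination: the stabilised phosphonate anion reacts with the unhindered methyl ketone and not with the ring ketone, which is shielded by the bridgehead, the quaternary C10 and the CMe2 bridge, and should give mainly the 13E enoate (the minor 13Z isomer is removed by chromatography); epimerisation at C9 would be of no consequence.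

**Step 4**
Reactants: 11 bicyclic keto enoate
Product: 15 ethyl (13E)-8-oxo-17-norlabda-2,13-dien-15-oate, via ring-opened cation 12 (not isolated), via silyl enol ether 13 (not isolated), via 9-epi ketone 14 (not isolated)
Conditions: Me3SiOTf (0.3 equiv), CH2Cl2, −40 → 0 °C; then 1 M HCl, THF, rt
Reagents that add atoms: none
Why: Proposed new method: Me3SiOTf silylates the C8 carbonyl oxygen of 11, and the strained C4–C7 cyclobutane bond, which is aligned with the carbonyl π system, then breaks heterolytically in a Grob-type fragmentation to the ring-B silyl enol ether that carries a tertiary cation at C4 (12); the closest known reactions are the Lewis-acid ring opening of nopinone and verbanone to 4-(2-propyl)cyclohexenyl derivatives and the vinylsilane-terminated cation–olefin cyclization, here joined in one operation. Ring A closes by attack of the silicon-bearing C3 of the (E)-vinylsilane on C4 (6-endo-trig cation–olefin closure through a chair), after which the silyl group leaves from C3 (β-silicon effect) to give the C2=C3 alkene and to return Me3SiOTf, so that a substoichiometric amount suffices. No ring-fusion centre is made here: C5 and C10 are carried from 1 and step 1 with C4 and C1 trans on ring B, so only the trans-decalin can form, and C4 becomes the gem-dimethyl quaternary carbon without a stereocentre. The one centre settled in this step is C9: the acidic work-up cleaves the silyl enol ether 13 and lets the kinetic 9-epi ketone 14 equilibrate through the C8–C9 enol, whose protonation on the α face (axial, anti to the C10 methyl group) leads to the equatorial 9β side chain of 15, expected to be the more stable epimer. The step needs cleavage of C4–C7 and not of C6–C7 (tertiary against primary cation), bond formation at C3 and not at C2 (silicon directs, and the six-ring chair is open only to C3), and capture of the cation before elimination or hydride shift (the chain on C10 is held gauche to C4 by ring B, and an isopropenyl by-product would be re-protonated to 12 under the acidic conditions); the electron-poor enoate should not compete as a π-nucleophile.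

**Step 5**
Reactants: 15 ethyl (13E)-8-oxo-17-norlabda-2,13-dien-15-oate
Product: 16 ethyl (13E)-8-oxo-17-norlabd-13-en-15-oate
Conditions: H2 (3 atm), RhCl(PPh3)3 (5 mol %), benzene–EtOH, rt
Reagents that add atoms: none
Why: Homogeneous hydrogenation with RhCl(PPh3)3, which reduces the cis-disubstituted ring-A alkene and should leave the trisubstituted conjugated C13=C14 bond and the ketone untouched; no stereocentre is formed.

**Step 6**
Reactants: 16 ethyl (13E)-8-oxo-17-norlabd-13-en-15-oate
Product: 17 ethyl (13E)-labda-8(17),13-dien-15-oate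
Conditions: Ph3PCH3Br, KN(SiMe3)2, THF, 0 °C; then 16, 0 → 40 °C
Reagents that add atoms: methyltriphenylphosphonium bromide, C[P+](c1ccccc1)(c1ccccc1)c1ccccc1.[Br-]
Why: Wittig methylenation: salt-free Ph3P=CH2 converts the C8 ketone into the exocyclic C8=C17 alkene, while the ethyl ester and the β,β-disubstituted enoate are inert at this temperature, and C9, which can epimerise under these conditions, stays as the equatorial 9β epimer, whose C8 carbonyl is also the one open to the ylide from the α face.

**Step 7**
Reactants: 17 ethyl (13E)-labda-8(17),13-dien-15-oate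
Product: 18 ethyl (13E)-8α,17-epoxylabd-13-en-15-oate
Conditions: mCPBA, NaHCO3, CH2Cl2, 0 °C
Reagents that add atoms: 3-chloroperbenzoic acid (mCPBA), OOC(=O)c1cccc(Cl)c1
Why: Prilezhaev epoxidation: the electron-rich 1,1-disubstituted C8=C17 alkene reacts and the electron-poor enoate does not, and the peracid attacks from the α face, away from the axial C10 methyl group, so that the oxygen becomes equatorial (8α) and C17 axial.

**Step 8**
Reactants: 18 ethyl (13E)-8α,17-epoxylabd-13-en-15-oate
Product: 19 (13E)-labd-13-ene-8α,15-diol
Conditions: LiAlH4, THF, 0 °C → rt; aqueous work-up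
Reagents that add atoms: none
Why: Hydride reduction with LiAlH4: the spiro-epoxide is opened by SN2 attack at the primary C17, which becomes the axial 8β methyl group and leaves the tertiary 8α alcohol with its configuration untouched, and the enoate is reduced by 1,2-addition to the primary allylic alcohol with the 13E alkene intact.

**Step 9**
Reactants: 19 (13E)-labd-13-ene-8α,15-diol
Product: 20 (13E)-8α-hydroxylabd-13-en-15-yl acetate (CNP0268033.1)
Conditions: Ac2O, pyridine, 0 °C → rt
Reagents that add atoms: acetic anhydride, CC(=O)OC(C)=O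
Why: Chemoselective O-acetylation: the primary allylic C15 alcohol is acylated by Ac2O in pyridine, whereas the hindered tertiary 8α alcohol does not react without a nucleophilic catalyst, which gives the target.

**Compound list**

1 | (1R,5R)-(+)-verbenone, (1R,5R)-4,6,6-trimethylbicyclo[3.1.1]hept-3-en-2-one | CC1=CC(=O)[C@@H]2C[C@H]1C2(C)C | starting material
2 | allyltrimethylsilane | C=CC[Si](C)(C)C | starting material
3 | 1-(trimethylsilyl)allyllithium, Me3SiCH(Li)CH=CH2 | [Li]C(C=C)[Si](C)(C)C | intermediate
4 | (E)-3-(trimethylsilyl)allylcopper, Me3SiCH=CHCH2Cu | [Cu]C/C=C/[Si](C)(C)C | intermediate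
5 | 4,6,6-trimethyl-2-(trimethylsilyloxy)-4-[(E)-3-(trimethylsilyl)prop-2-enyl]bicyclo[3.1.1]hept-2-ene, silylallyl chain anti to the CMe2 bridge, bridgeheads as in 1 | C[C@@]1(C/C=C/[Si](C)(C)C)C=C(O[Si](C)(C)C)[C@@H]2C[C@H]1C2(C)C | intermediate
6 | methyl vinyl ketone (but-3-en-2-one) | CC(=O)C=C | starting material
7 | (Z)-silyl enol ether of the Michael adduct: 4,6,6-trimethyl-3-[3-(trimethylsilyloxy)but-2-enyl]-4-[(E)-3-(trimethylsilyl)prop-2-enyl]bicyclo[3.1.1]heptan-2-one | C[C@@]1(C/C=C/[Si](C)(C)C)[C@H](C/C=C(/C)O[Si](C)(C)C)C(=O)[C@@H]2C[C@H]1C2(C)C | intermediate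
8 | 4,6,6-trimethyl-3-(3-oxobutyl)-4-[(E)-3-(trimethylsilyl)prop-2-enyl]bicyclo[3.1.1]heptan-2-one, both chains anti to the CMe2 bridge | C[C@@]1(C/C=C/[Si](C)(C)C)[C@H](CCC(C)=O)C(=O)[C@@H]2C[C@H]1C2(C)C | intermediate
9 | triethyl phosphonoacetate | CCOC(=O)CP(=O)(OCC)OCC | starting material
10 | sodium salt of the triethyl phosphonoacetate carbanion | CCOC(=O)[CH-]P(=O)(OCC)OCC.[Na+] | intermediate
11 | ethyl (2E)-3-methyl-5-{4,6,6-trimethyl-2-oxo-4-[(E)-3-(trimethylsilyl)prop-2-enyl]bicyclo[3.1.1]hept-3-yl}pent-2-enoate, stereocentres as in 8 | C[C@@]1(C/C=C/[Si](C)(C)C)[C@H](CC/C(C)=C/C(=O)OCC)C(=O)[C@@H]2C[C@H]1C2(C)C | intermediate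
12 | ring-opened tertiary C4 cation (ring-B silyl enol ether, vinylsilane on C10), triflate ion pair | CCOC(=O)/C=C(\C)CC[C@H]1[C@@](C)(C/C=C/[Si](C)(C)C)[C@@H](CC=C1O[Si](C)(C)C)[C+](C)C.[O-]S(=O)(=O)C(F)(F)F | intermediate
13 | ethyl (13E)-8-(trimethylsilyloxy)-17-nor-9-epi-labda-2,7,13-trien-15-oate | CCOC(=O)/C=C(\C)CC[C@H]1[C@@]2(C)CC=CC(C)(C)[C@@H]2CC=C1O[Si](C)(C)C | intermediate
14 | ethyl (13E)-8-oxo-17-nor-9-epi-labda-2,13-dien-15-oate (9βH) | CCOC(=O)/C=C(\C)CC[C@H]1[C@@]2(C)CC=CC(C)(C)[C@@H]2CCC1=O | intermediate
15 | ethyl (13E)-8-oxo-17-norlabda-2,13-dien-15-oate | CCOC(=O)/C=C(\C)CC[C@@H]1[C@@]2(C)CC=CC(C)(C)[C@@H]2CCC1=O | intermediate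
16 | ethyl (13E)-8-oxo-17-norlabd-13-en-15-oate | CCOC(=O)/C=C(\C)CC[C@@H]1[C@@]2(C)CCCC(C)(C)[C@@H]2CCC1=O | intermediate
17 | ethyl (13E)-labda-8(17),13-dien-15-oate | CCOC(=O)/C=C(\C)CC[C@@H]1[C@@]2(C)CCCC(C)(C)[C@@H]2CCC1=C | intermediate
18 | ethyl (13E)-8α,17-epoxylabd-13-en-15-oate | CCOC(=O)/C=C(\C)CC[C@@H]1[C@@]2(C)CCCC(C)(C)[C@@H]2CC[C@]12CO2 | intermediate
19 | (13E)-labd-13-ene-8α,15-diol | OC/C=C(\C)CC[C@@H]1[C@@]2(C)CCCC(C)(C)[C@@H]2CC[C@@]1(C)O | intermediate
20 | (13E)-8α-hydroxylabd-13-en-15-yl acetate, (5S,8R,9R,10S), CNP0268033.1 | CC(=O)OC/C=C(\C)CC[C@@H]1[C@@]2(C)CCCC(C)(C)[C@@H]2CC[C@@]1(C)O | target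

**Step count and risks**

Total steps: 9. Longest linear sequence: 9 steps (from 1).

Steps most likely to fail:

Step 4 (proposed new method). The fragmentation may not start with Me3SiOTf alone. The C4 cation may also be lost by proton loss or hydride shift before the E-vinylsilane captures it, since endocyclic closure is slower for an E- than for a Z-vinylsilane. The C9 equilibration in the work-up may stop short. Fallback with known chemistry, from 11 back to 15: BF3·OEt2, Ac2O and Zn(OAc)2 (the known acetolytic opening of nopinone-type cyclobutyl ketones) should give the ring-opened enol acetate with a tertiary acetate at C4, ethyl (2E)-5-{2-acetoxy-5-(2-acetoxypropan-2-yl)-6-methyl-6-[(E)-3-(trimethylsilyl)prop-2-enyl]cyclohex-2-en-1-yl}-3-methylpent-2-enoate F1. SnCl4 in CH2Cl2 at −78 °C then ionises the tertiary acetate for a conventional vinylsilane-terminated cation cyclization to ethyl (13E)-8-acetoxy-17-nor-9-epi-labda-2,7,13-trien-15-oate F2. K2CO3 in EtOH cleaves the enol acetate and equilibrates C9, which returns to 15.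

Step 1. 1,2-Addition or low conversion may occur at the fully substituted, bridge-shielded β-carbon, and some bond formation may occur through the silicon-bearing terminus (that allylsilane isomer could still close ring A, to the C1=C2 alkene, and converge at 16). Fallback, from 1 back to 5: CH2=CHCH2MgBr, CuBr·SMe2, LiCl and Me3SiCl in THF at −78 °C (conjugate allylation with silyl trapping) give 4-allyl-4,6,6-trimethyl-2-(trimethylsilyloxy)bicyclo[3.1.1]hept-2-ene F3. Cross-metathesis of F3 with excess vinyltrimethylsilane and the second-generation Grubbs catalyst (CH2Cl2, 40 °C) installs the E-vinylsilane and returns to 5.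

Step 2. Reaction at the congested C9 may be slow, or the Lewis acid may open the cyclobutane prematurely once the ring ketone is regenerated. Fallback, from 5 back to 8: MeLi in THF at 0 °C cleaves the silyl enol ether to the regiodefined lithium enolate F4. This is added at −78 °C to 3-(trimethylsilyl)but-3-en-2-one, an α-silyl vinyl ketone that tolerates aprotic enolate Michael addition, to give the α-silyl diketone 4,6,6-trimethyl-3-[3-oxo-2-(trimethylsilyl)butyl]-4-[(E)-3-(trimethylsilyl)prop-2-enyl]bicyclo[3.1.1]heptan-2-one F5. KOH in MeOH at 0 °C removes the α-silyl group and returns to 8 without any Lewis acid.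

**Further compounds**

F1 | step 4 | ethyl (2E)-5-{2-acetoxy-5-(2-acetoxypropan-2-yl)-6-methyl-6-[(E)-3-(trimethylsilyl)prop-2-enyl]cyclohex-2-en-1-yl}-3-methylpent-2-enoate, stereocentres as in 11 | CCOC(=O)/C=C(\C)CC[C@H]1[C@@](C)(C/C=C/[Si](C)(C)C)[C@@H](CC=C1OC(C)=O)C(C)(C)OC(C)=O
F2 | step 4 | ethyl (13E)-8-acetoxy-17-nor-9-epi-labda-2,7,13-trien-15-oate | CCOC(=O)/C=C(\C)CC[C@H]1[C@@]2(C)CC=CC(C)(C)[C@@H]2CC=C1OC(C)=O
F3 | step 1 | 4-allyl-4,6,6-trimethyl-2-(trimethylsilyloxy)bicyclo[3.1.1]hept-2-ene, allyl group anti to the CMe2 bridge | C[C@@]1(CC=C)C=C(O[Si](C)(C)C)[C@@H]2C[C@H]1C2(C)C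
F4 | step 2 | lithium enolate of 4,6,6-trimethyl-4-[(E)-3-(trimethylsilyl)prop-2-enyl]bicyclo[3.1.1]heptan-2-one | C[C@@]1(C/C=C/[Si](C)(C)C)C=C(O[Li])[C@@H]2C[C@H]1C2(C)C
F5 | step 2 | 4,6,6-trimethyl-3-[3-oxo-2-(trimethylsilyl)butyl]-4-[(E)-3-(trimethylsilyl)prop-2-enyl]bicyclo[3.1.1]heptan-2-one, mixture at the silyl-bearing side-chain carbon | C[C@@]1(C/C=C/[Si](C)(C)C)[C@H](CC([Si](C)(C)C)C(C)=O)C(=O)[C@@H]2C[C@H]1C2(C)C
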